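**Strategy**

With ring A as C1–C5/C10 and ring B as C5–C10 (C11 on C9, C12 on C8), ring B is (R)-carvone and its isopropenyl group on C5 already contains C3, C4 and the C4 methyl. The route rests on cutting ring A at C2–C3 and the side chain at C4. In one operation an α-keto radical at C2 closes ring A by 6-endo attack on the isopropenyl CH2 (C3), and the tertiary C4 radical is allylated anti to the C10 methyl, giving the trans-decalin with its C4 quaternary centre. The precursor is a carvone-derived enone whose quaternary C10 carries a methyl group cis and an iodoacetyl group trans to the isopropenyl group.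

Key step: step 5

Remarks on the chemistry:
- The decalin locants above are used throughout; α is the face of H-5, β the face of the C10 methyl. The target has 1α-OH (axial), 3β-Cl (equatorial), 4β-methyl, 4α-homoprenyl, 9α-H.
- Assumption: 3 (epimers at the future C10), 6 (carbinol epimers) and 25 (anomers) are carried as mixtures, because these centres are planarised or oxidised in the following step.
- After the key step C1 is masked as a silyl enol ether and C9 is methylenated and hydroborated before the ring A enone is made. This way only one enone is present during conjugate borylation, and C1 is still trigonal when hydrogen is delivered to C9.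
- The homoprenyl alkene is introduced only after the selenium dioxide step, which it would not survive.

**Route**

Step 1
Reactants: 1 (R)-carvone
Product: 3 6-methylcarvone (methyl mainly trans to isopropenyl), via carvone lithium dienolate 2 (not isolated)
Conditions: LiN(iPr)2, THF, −78 °C; MeI, −78 to −20 °C
Reagents that add atoms: iodomethane, CI; LiN(iPr)2, [Li]N(C(C)C)C(C)C (lithium only in 2)
Why: Kinetic α′-deprotonation at the future C10 gives the cross-conjugated lithium dienolate and enolate alkylation with iodomethane installs the C10 methyl, mainly anti to the isopropenyl group; the configuration of this carbon is not critical because it is enolised again in step 2.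

Step 2
Reactants: 3 6-methylcarvone; 4 acetaldehyde
Product: 6 aldol adduct (C10 methyl cis and 1-hydroxyethyl trans to isopropenyl; carbinol epimers), via lithium enolate 5 (not isolated)
Conditions: LiN(iPr)2, THF, −78 °C; MeCHO, −78 °C; AcOH quench at −78 °C
Reagents that add atoms: acetaldehyde (4), CC=O; LiN(iPr)2, [Li]N(C(C)C)C(C)C (lithium only in 5)
Why: Aldol addition of the tetrasubstituted lithium enolate to acetaldehyde takes place on the face anti to the neighbouring C5 isopropenyl group, which sets the quaternary C10 with its methyl cis and the new two-carbon arm (C1, C2) trans to isopropenyl; the cold acidic quench prevents retro-aldol cleavage.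

Step 3
Reactants: 6 aldol adduct
Product: 7 6-acetyl-6-methylcarvone (acetyl trans to isopropenyl)
Conditions: Dess–Martin periodinane, NaHCO3, CH2Cl2, 0 °C to rt
Reagents that add atoms: none
Why: Dess–Martin oxidation of the secondary alcohol under buffered, neutral conditions gives the methyl ketone without retro-aldol cleavage, and the quaternary C10 cannot epimerise.

Step 4
Reactants: 7 6-acetyl-6-methylcarvone
Product: 9 iodoacetyl ketone (radical precursor), via trimethylsilyl enol ether 8 (not isolated)
Conditions: Me3SiCl, LiN(SiMe3)2, THF, −78 °C (in situ trapping); then N-iodosuccinimide, −78 to 0 °C, dark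
Reagents that add atoms: N-iodosuccinimide, O=C1CCC(=O)N1I; chlorotrimethylsilane, C[Si](C)(C)Cl (silicon only in 8)
Why: Kinetic enolisation can occur only at the acetyl CH3 (C10 is quaternary and the enone offers only γ-hydrogens), and electrophilic iodination of the silyl enol ether with N-iodosuccinimide gives the α-iodo ketone regiospecifically.

Step 5
Reactants: 9 iodoacetyl ketone; 10 allyltributylstannane
Product: 11 4α-allyl-4β,8,10β-trimethyl-trans-decal-7-ene-1,9-dione (5α-H)
Conditions: Bu3SnCH2CH=CH2 (3 equiv), AIBN (in portions), degassed benzene (0.02 M in 9), 80 °C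
Reagents that add atoms: allyltributylstannane (10), C=CC[Sn](CCCC)(CCCC)CCCC
Why: Tributyltin radical abstracts iodine from 9 to give an electrophilic α-keto radical at C2, which adds to the electron-rich CH2 terminus (C3) of the isopropenyl group; the tertiary, nucleophilic C4 radical then adds to the allylstannane and expels Bu3Sn•, which carries the chain (a C4 radical that first takes iodine from 9 re-enters through the tertiary iodide). The closest known reaction types are the 6-endo cyclisation of α-carbonyl radicals onto 1,1-disubstituted alkenes and the Keck allyl transfer to tertiary radicals. Ring A closes in the 6-endo-trig mode through a chair transition state in which the acyl arm on C10 and the alkene on C5, trans and both equatorial on ring B, can only give the trans ring fusion. The one new stereocentre, C4, is controlled by the axial C10 methyl: the stannane should approach the α face, anti to this 1,3-related methyl, so that allyl becomes equatorial and the C4 methyl axial (β). The step needs 6-endo over 5-exo closure, attack on the isopropenyl group and not on the C7=C8 enone, and ring closure before allyl transfer to C2; the first follows from the polarity match and the tertiary radical formed (5-exo would build a quaternary centre beside C5), the second from the mismatch between an electrophilic radical and the electron-poor enone, the third from pre-organisation by the quaternary C10 together with a low stannane concentration.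

Step 6
Reactants: 11 allyl decalindione
Product: 13 C1 tert-butyldimethylsilyl enol ether (C1=C2) of 11, via C1 lithium enolate 12 (not isolated)
Conditions: LiN(SiMe3)2, THF, −78 °C; tBuMe2SiOTf, −78 to 0 °C
Reagents that add atoms: tert-butyldimethylsilyl trifluoromethanesulfonate, CC(C)(C)[Si](C)(C)OS(=O)(=O)C(F)(F)F; LiN(SiMe3)2, [Li]N([Si](C)(C)C)[Si](C)(C)C (lithium only in 12)
Why: Kinetic enolisation is possible only at C2 (C10 is quaternary, the C9 enone has only γ-hydrogens), and O-silylation of the lithium enolate masks C1 as a silyl enol ether that shields this ketone in steps 7 and 8 and later serves for dehydrogenation.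

Step 7
Reactants: 13 silyl enol ether
Product: 14 9-methylene triene (C9=C11)
Conditions: Ph3PCH3Br, KN(SiMe3)2, toluene, 0 °C; then 13, 90 °C
Reagents that add atoms: methyltriphenylphosphonium bromide, C[P+](c1ccccc1)(c1ccccc1)c1ccccc1.[Br-]
Why: Wittig methylenation of the only free carbonyl (C9) with the small, alkoxide-free methylene ylide at elevated temperature, as used for hindered ketones, introduces C11; the silyl enol ether and the alkenes are inert to the ylide.

Step 8
Reactants: 14 triene
Product: 16 diol (4α-3-hydroxypropyl; 9β-hydroxymethyl; 9α-H), via bis(9-BBN) adduct 15 (not isolated)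
Conditions: 9-BBN (2.5 equiv), THF, 0 to 45 °C; then NaBO3·4H2O, H2O, rt
Reagents that add atoms: sodium perborate (oxygen), [Na+].[Na+].O[B-]1(O)OO[B-](O)(O)OO1; 9-borabicyclo[3.3.1]nonane, B1C2CCCC1CCC2 (boron only in 15)
Why: Anti-Markovnikov hydroboration with 9-BBN takes only the two terminal CH2= groups (allyl and C9=C11) and leaves the trisubstituted C7=C8 alkene and the hindered silyl enol ether, hydrogen being delivered to C9 on the α face anti to the C10 methyl (C1 is trigonal and leaves that face open) so that 9α-H and 9β-CH2OH result; perborate oxidation proceeds with retention.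

Step 9
Reactants: 16 diol
Product: 17 diacetate
Conditions: Ac2O, pyridine, DMAP (cat.), CH2Cl2, 0 °C to rt
Reagents that add atoms: acetic anhydride, CC(=O)OC(C)=O
Why: Acylation of both primary alcohols gives esters that should survive the ring A sequence and provide the ester-protected homoallylic system suited to the later allylic oxidation.

Step 10
Reactants: 17 diacetate
Product: 18 Δ2-en-1-one
Conditions: Pd(OAc)2 (1.1 equiv), MeCN, 40 °C
Reagents that add atoms: none
Why: Saegusa–Ito oxidation: the silyl enol ether is transmetalated to a C2 palladium enolate and β-hydride elimination toward C3, the only position with hydrogens, gives the C2=C3 enone; the lone trisubstituted alkene and the esters do not interfere.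

Step 11
Reactants: 18 enone
Product: 19 3α-(pinacolboryl) 1-ketone
Conditions: CuCl (5 mol %), NaOtBu (10 mol %), DPEphos (5 mol %), B2pin2, MeOH (2 equiv), THF, rt
Reagents that add atoms: bis(pinacolato)diboron, CC1(C)OB(OC1(C)C)B1OC(C)(C)C(C)(C)O1
Why: Copper-catalysed conjugate borylation of the only enone: the copper–boryl species adds to C3 by axial attack on the α face, anti to the β-methyls on C4 and C10, and methanol protonates the enolate, giving the axial 3α-boronate.

Step 12
Reactants: 19 boryl ketone
Product: 20 1α-hydroxy-3α-boronate
Conditions: NaBH4, MeOH/THF, −20 to 0 °C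
Reagents that add atoms: none
Why: Borohydride reduction of the ketone: the axial C3 boronate, together with the axial hydrogens on C5 and C9, closes the α-axial trajectory, so hydride should be delivered from the β face to give the axial 1α-alcohol; the esters are untouched at low temperature.

Step 13
Reactants: 20 hydroxy boronate
Product: 21 1α-triethylsilyl ether
Conditions: Et3SiOTf, 2,6-lutidine, CH2Cl2, −40 to 0 °C
Reagents that add atoms: triethylsilyl trifluoromethanesulfonate, CC[Si](CC)(CC)OS(=O)(=O)C(F)(F)F
Why: Silylation of the hindered secondary alcohol with the silyl triflate distinguishes O1 from the oxygen introduced next at C3 and protects it through the later oxidations, while remaining removable by fluoride under mild acid conditions.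

Step 14
Reactants: 21 silyl ether boronate
Product: 22 3α-alcohol
Conditions: NaBO3·4H2O, THF/H2O, 0 °C to rt
Reagents that add atoms: sodium perborate (oxygen), [Na+].[Na+].O[B-]1(O)OO[B-](O)(O)OO1
Why: Oxidation of the C–B bond by perborate (1,2-shift of C3 from boron to oxygen) occurs with retention and gives the axial 3α-alcohol; the nearly neutral medium spares the acetates and limits 1,3-silyl transfer.

Step 15
Reactants: 22 3α-alcohol
Product: 23 3β-chloride
Conditions: PPh3, CCl4, ClCH2CH2Cl, 70 °C
Reagents that add atoms: tetrachloromethane, ClC(Cl)(Cl)Cl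
Why: Appel reaction: the axial oxyphosphonium group on C3 is displaced from the rear by chloride (SN2) with inversion to give the equatorial 3β-chloride, departure being assisted by relief of the syn-axial strain with the C1 silyl ether; the neutral conditions leave esters, silyl ether and alkene intact.

Step 16
Reactants: 23 chloride
Product: 24 C12 enal (8-formyl)
Conditions: SeO2, 1,4-dioxane, 80 °C
Reagents that add atoms: selenium dioxide, O=[Se]=O
Why: Riley allylic oxidation (ene reaction followed by 2,3-sigmatropic shift) attacks the methyl group on the more substituted alkene carbon C8, since the other allylic position on that side, C9–H, is tertiary and flanked by the quaternary C10; any C12 alcohol formed alongside the enal converges in step 18.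

Step 17
Reactants: 24 enal diacetate
Product: 25 lactol (C11–O–C12 hemiacetal; chain 3-hydroxypropyl)
Conditions: K2CO3, MeOH, 0 °C to rt
Reagents that add atoms: none
Why: Base-catalysed transesterification removes both acetates, and the freed C11 hydroxyl closes onto the C12 aldehyde to a five-membered lactol, which masks the ring B oxygens and leaves the chain alcohol as the only free primary hydroxyl group.

Step 18
Reactants: 25 lactol
Product: 26 butenolide aldehyde (C12 carbonyl; O on C11; chain 3-oxopropyl)
Conditions: TEMPO (20 mol %), PhI(OAc)2 (2.5 equiv), CH2Cl2, rt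
Reagents that add atoms: none
Why: Oxoammonium-mediated (TEMPO) oxidation converts the primary alcohol into the aldehyde and the lactol into the butenolide in one operation; no water is present, so the aldehyde should not be oxidised further.

Step 19
Reactants: 26 butenolide aldehyde
Product: 27 homoprenyl butenolide
Conditions: iPrPPh3I, n-BuLi, THF, 0 °C; then 26, −78 to 0 °C
Reagents that add atoms: isopropyltriphenylphosphonium iodide, CC(C)[P+](c1ccccc1)(c1ccccc1)c1ccccc1.[I-]
Why: Wittig olefination of the unhindered aldehyde with the isopropylidene ylide completes the homoprenyl chain; at low temperature the lactone should not compete, and the step is placed after step 16 because the isopropylidene group would not survive selenium dioxide.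

Step 20
Reactants: 27 homoprenyl butenolide
Product: 28 11,12-diol
Conditions: LiAlH4, Et2O, −20 to 0 °C
Reagents that add atoms: none
Why: Hydride reduction of the unsaturated lactone by 1,2-addition gives the allylic 1,4-diol, while the hindered secondary chloride, the silyl ether and both alkenes are inert to LiAlH4 at this temperature; C9 is not affected.

Step 21
Reactants: 28 diol
Product: 30 1α-triethylsilyl ether of the dialdehyde, via bis(alkoxydimethylsulfonium) dichloride 29 (not isolated)
Conditions: (COCl)2, DMSO, CH2Cl2, −78 °C; then Et3N, −78 to −30 °C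
Reagents that add atoms: dimethyl sulfoxide, CS(C)=O (sulfur and carbon only in 29)
Why: Swern oxidation: both hydroxyl groups are converted into alkoxysulfonium ions before base is added, so the dialdehyde forms without lactol or lactone formation, and the low temperature keeps the enolisable C9 centre from epimerising.

Step 22
Reactants: 30 silyl ether dialdehyde
Product: 31 target CNP0155449.1
Conditions: HF·pyridine, pyridine, THF, 0 °C to rt
Reagents that add atoms: none
Why: Fluoride-mediated cleavage of the Si–O bond under buffered, mildly acidic conditions frees the 1α-hydroxyl group without a base that could epimerise C9 or isomerise the enedial.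

**Compound list**

1 | (R)-carvone, (5R)-2-methyl-5-(prop-1-en-2-yl)cyclohex-2-en-1-one | CC(=C)[C@@H]1CC=C(C)C(=O)C1 | starting material
2 | carvone lithium dienolate (O-lithio, enolised toward the α′ carbon) | CC(=C)[C@@H]1CC=C(C)C(O[Li])=C1 | intermediate
3 | 6-methylcarvone, (5R)-2,6-dimethyl-5-(prop-1-en-2-yl)cyclohex-2-en-1-one, methyl mainly trans to isopropenyl (this carbon is C10) | CC(=C)[C@@H]1CC=C(C)C(=O)[C@H]1C | intermediate
4 | acetaldehyde | CC=O | starting material
5 | lithium enolate of 3 (tetrasubstituted) | CC(=C)[C@@H]1CC=C(C)C(O[Li])=C1C | intermediate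
6 | 6-(1-hydroxyethyl)-2,6-dimethyl-5-(prop-1-en-2-yl)cyclohex-2-en-1-one, methyl cis and hydroxyethyl trans to isopropenyl, carbinol epimers | CC(=C)[C@@H]1CC=C(C)C(=O)[C@@]1(C)C(C)O | intermediate
7 | 6-acetyl-2,6-dimethyl-5-(prop-1-en-2-yl)cyclohex-2-en-1-one, acetyl trans to isopropenyl | CC(=C)[C@@H]1CC=C(C)C(=O)[C@@]1(C)C(C)=O | intermediate
8 | trimethylsilyl enol ether of the acetyl group of 7 | CC(=C)[C@@H]1CC=C(C)C(=O)[C@@]1(C)C(=C)O[Si](C)(C)C | intermediate
9 | 6-(iodoacetyl)-2,6-dimethyl-5-(prop-1-en-2-yl)cyclohex-2-en-1-one, iodoacetyl trans and methyl cis to isopropenyl | CC(=C)[C@@H]1CC=C(C)C(=O)[C@@]1(C)C(=O)CI | intermediate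
10 | allyltributylstannane | C=CC[Sn](CCCC)(CCCC)CCCC | starting material
11 | 4α-allyl-4β,8,10β-trimethyl-trans-decal-7-ene-1,9-dione (5α-H) | C=CC[C@]1(C)CCC(=O)[C@]2(C)C(=O)C(C)=CC[C@@H]12 | intermediate
12 | C1 lithium enolate (C1=C2) of 11 | C=CC[C@]1(C)CC=C(O[Li])[C@]2(C)C(=O)C(C)=CC[C@@H]12 | intermediate
13 | 1-(tert-butyldimethylsilyloxy)-Δ1 enol ether of 11, 9-ketone retained | C=CC[C@]1(C)CC=C(O[Si](C)(C)C(C)(C)C)[C@]2(C)C(=O)C(C)=CC[C@@H]12 | intermediate
14 | 4α-allyl-1-(tert-butyldimethylsilyloxy)-4β,8,10β-trimethyl-9-methylene-trans-decala-1,7-diene | C=CC[C@]1(C)CC=C(O[Si](C)(C)C(C)(C)C)[C@]2(C)C(=C)C(C)=CC[C@@H]12 | intermediate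
15 | bis(9-BBN) adduct of 14, boron on C11 and on the chain terminus | C1CCC2CCCC1B2CCC[C@]1(C)CC=C(O[Si](C)(C)C(C)(C)C)[C@]2(C)[C@@H](CB3C4CCCC3CCC4)C(C)=CC[C@@H]12 | intermediate
16 | diol: 4α-(3-hydroxypropyl), 9β-(hydroxymethyl), 9α-H, 1-silyl enol ether, Δ7 | OCCC[C@]1(C)CC=C(O[Si](C)(C)C(C)(C)C)[C@]2(C)[C@@H](CO)C(C)=CC[C@@H]12 | intermediate
17 | diacetate of 16 | CC(=O)OCCC[C@]1(C)CC=C(O[Si](C)(C)C(C)(C)C)[C@]2(C)[C@@H](COC(C)=O)C(C)=CC[C@@H]12 | intermediate
18 | Δ2,Δ7-dien-1-one diacetate | CC(=O)OCCC[C@]1(C)C=CC(=O)[C@]2(C)[C@@H](COC(C)=O)C(C)=CC[C@@H]12 | intermediate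
19 | 3α-(pinacolboryl)-1-ketone diacetate | CC(=O)OCCC[C@]1(C)[C@H](B3OC(C)(C)C(C)(C)O3)CC(=O)[C@]2(C)[C@@H](COC(C)=O)C(C)=CC[C@@H]12 | intermediate
20 | 1α-hydroxy-3α-(pinacolboryl) diacetate | CC(=O)OCCC[C@]1(C)[C@H](B3OC(C)(C)C(C)(C)O3)C[C@H](O)[C@]2(C)[C@@H](COC(C)=O)C(C)=CC[C@@H]12 | intermediate
21 | 1α-(triethylsilyloxy)-3α-(pinacolboryl) diacetate | CC(=O)OCCC[C@]1(C)[C@H](B3OC(C)(C)C(C)(C)O3)C[C@H](O[Si](CC)(CC)CC)[C@]2(C)[C@@H](COC(C)=O)C(C)=CC[C@@H]12 | intermediate
22 | 3α-hydroxy-1α-(triethylsilyloxy) diacetate | CC(=O)OCCC[C@]1(C)[C@H](O)C[C@H](O[Si](CC)(CC)CC)[C@]2(C)[C@@H](COC(C)=O)C(C)=CC[C@@H]12 | intermediate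
23 | 3β-chloro-1α-(triethylsilyloxy) diacetate | CC(=O)OCCC[C@]1(C)[C@@H](Cl)C[C@H](O[Si](CC)(CC)CC)[C@]2(C)[C@@H](COC(C)=O)C(C)=CC[C@@H]12 | intermediate
24 | C12 enal (8-formyl) of 23 | CC(=O)OCCC[C@]1(C)[C@@H](Cl)C[C@H](O[Si](CC)(CC)CC)[C@]2(C)[C@@H](COC(C)=O)C(C=O)=CC[C@@H]12 | intermediate
25 | lactol (C11–O–C12 hemiacetal, anomers) with 4α-(3-hydroxypropyl) chain | OCCC[C@]1(C)[C@@H](Cl)C[C@H](O[Si](CC)(CC)CC)[C@]2(C)[C@@H](CO3)C(C3O)=CC[C@@H]12 | intermediate
26 | butenolide (C12 carbonyl, O on C11) with 4α-(3-oxopropyl) chain | O=CCC[C@]1(C)[C@@H](Cl)C[C@H](O[Si](CC)(CC)CC)[C@]2(C)[C@@H](CO3)C(C3=O)=CC[C@@H]12 | intermediate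
27 | butenolide with 4α-(4-methylpent-3-enyl) chain | CC(C)=CCC[C@]1(C)[C@@H](Cl)C[C@H](O[Si](CC)(CC)CC)[C@]2(C)[C@@H](CO3)C(C3=O)=CC[C@@H]12 | intermediate
28 | 11,12-diol, 3β-chloro, 1α-(triethylsilyloxy), Δ7 | CC(C)=CCC[C@]1(C)[C@@H](Cl)C[C@H](O[Si](CC)(CC)CC)[C@]2(C)[C@@H](CO)C(CO)=CC[C@@H]12 | intermediate
29 | 11,12-bis(dimethylsulfoniooxy) dichloride of 28 | CC(C)=CCC[C@]1(C)[C@@H](Cl)C[C@H](O[Si](CC)(CC)CC)[C@]2(C)[C@@H](CO[S+](C)C)C(CO[S+](C)C)=CC[C@@H]12.[Cl-].[Cl-] | intermediate
30 | 1α-triethylsilyl ether of the target dialdehyde | CC(C)=CCC[C@]1(C)[C@@H](Cl)C[C@H](O[Si](CC)(CC)CC)[C@]2(C)[C@@H](C=O)C(C=O)=CC[C@@H]12 | intermediate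
31 | CNP0155449.1: 3β-chloro-1α-hydroxy-4β,10β-dimethyl-4α-(4-methylpent-3-enyl)-trans-decal-7-ene-8,9β-dicarbaldehyde | CC(C)=CCC[C@]1(C)[C@@H](Cl)C[C@H](O)[C@]2(C)[C@@H](C=O)C(C=O)=CC[C@@H]12 | target

**Step count and risk**

Total step count: 22. Longest linear sequence: 22 steps from (R)-carvone (1).

Steps most likely to fail:

1. Step 5. Allyl transfer to the C2 radical before ring closure, or loss of HI from the tertiary iodide that iodine transfer produces, would drain the cascade. The fallback separates the two events and sets out from 9. Without any allyl donor, 9 is cyclised by iodine-atom transfer (Bu3SnSnBu3 cat., sunlamp, benzene, 80 °C) to the tertiary C4 iodide F1. The isolated F1 is then allylated with 10 and AIBN in benzene at 80 °C, which brings the route back at 11.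

2. Step 15. Elimination toward C2 through the antiperiplanar 2β-hydrogen, or a 1,2-methyl shift from C4, may outrun rear-side displacement at the neopentylic C3. The fallback replaces polar substitution by a radical and sets out from 22. Acylation with methyl chlorooxoacetate (Et3N, DMAP) gives the methyl oxalate F2, and one equivalent of CsOH in THF/H2O gives the caesium oxalate F3. Irradiation of F3 with visible light in the presence of Ir[dF(CF3)ppy]2(dtbbpy)PF6 and ethyl trichloroacetate as chlorine-atom donor releases the C3 radical. This radical should take chlorine on the β face, since the syn-axial silyl ether on C1 screens the α face, and the route comes back at 23.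

3. Step 7. Addition of the ylide to the C9 carbonyl, flanked by the quaternary C10 and the C8 methyl, may be too slow, with enolisation toward C6 taking over. The fallback is a Peterson olefination with a small, weakly basic nucleophile and sets out from 13. Me3SiCH2Li/CeCl3 in THF at −78 °C adds to C9 to give the β-hydroxysilane F4, and KH in THF effects syn-elimination of F4, which brings the route back at 14.

Further compounds
F1 | step 5 | 4-iodo-4,8,10β-trimethyl-trans-decal-7-ene-1,9-dione (C4 epimers) | CC1(I)CCC(=O)[C@]2(C)C(=O)C(C)=CC[C@@H]12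
F2 | step 15 | 3α-methyl oxalate of 22 | CC(=O)OCCC[C@]1(C)[C@H](OC(=O)C(=O)OC)C[C@H](O[Si](CC)(CC)CC)[C@]2(C)[C@@H](COC(C)=O)C(C)=CC[C@@H]12
F3 | step 15 | caesium 3α-oxalate of 22 | CC(=O)OCCC[C@]1(C)[C@H](OC(=O)C([O-])=O)C[C@H](O[Si](CC)(CC)CC)[C@]2(C)[C@@H](COC(C)=O)C(C)=CC[C@@H]12.[Cs+]
F4 | step 7 | 9-hydroxy-9-(trimethylsilylmethyl) adduct of 13 (C9 epimers) | C=CC[C@]1(C)CC=C(O[Si](C)(C)C(C)(C)C)[C@]2(C)C(O)(C[Si](C)(C)C)C(C)=CC[C@@H]12
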